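## Structural features

The target is a 2,3-dihydrobenzofuran: a benzene ring (ring A) fused to a five-membered oxygen ring (ring B: O1, C2, C3, C3a, C7a). C2 carries a 3,4,5-trimethoxyphenyl group (ring C), C3 a hydroxymethyl group, and C5 of ring A, para to O1, an (E)-3-hydroxyprop-1-enyl chain. C2 (R) and C3 (S) are adjacent and are the only stereocenters, with the aryl and hydroxymethyl groups trans, so the whole stereochemical problem sits on one C–C bond. The C2–O1 bond is both benzylic and an aryl ether bond, so acid can ionise it (epimerisation at C2 or ring opening). H3 is benzylic and β to O1, so base or oxidants can drive elimination or aromatisation, and the cinnamyl alcohol is sensitive to acid and electrophiles. The real difficulty is control of the absolute configuration of the C2/C3 pair in a ring that has no other functional group to direct a reagent. The handle is the chain O1–C2–C3–CH2–OH: three contiguous carbons with oxygen on the first and the last. This 1,3-dioxygenated unit is what remains when a cyclopropane made of C2, C3 and the CH2 carbon is opened by an electrophile at CH2 and an oxygen nucleophile at C2, and O1 is already held on ring A within reach of C2.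

## Logic of the disconnections

15 from 14. No skeletal bond is cut; the allylic CH2OH of the C5 side chain is taken back to a methyl ester. The reason lies in the key step: an alkene conjugated to an ester is electron-poor and should ignore divalent mercury, whereas an allylic alcohol would be oxymercurated. The gain is that the three-carbon side chain is carried from the start as one robust unit. The forward step must reduce the ester 1,2 and leave the alkene, ring B and the free primary alcohol alone.

14 from 12. The C–O bond of the C3 hydroxymethyl group is exchanged for a C–Hg bond. A primary alkylmercury halide is what an electrophilic opening of a three-membered ring by mercury leaves behind, so this cut exposes the retron of the key step. The skeleton is not simplified, but the oxygen no longer has to be carried through the ring construction. The forward step must turn C–Hg into C–O faster than the intermediate radical captures hydrogen, and must not reduce the acrylate.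

12 from 10. The O1–C2 bond is cut and the CH2 carbon is rejoined to C2, which folds ring B back into a trans-1,2-diarylcyclopropane with a free ortho phenol. This is the strategic cut. The C2/C3 pair becomes the pair of stereocenters of a cyclopropane, for which stereospecific syntheses exist, and ring B with its acid-labile benzylic ether is absent until late. The forward step must break C2–CH2 and not C3–CH2, deliver O1 to C2 with clean inversion, and spare two electron-rich arenes and the alkene.

10 from 7 and 9. The bond between the cyclopropane carbon that becomes C3 and the ring A carbon that becomes C3a is cut. This divides the molecule into two halves of similar size, each reachable in one to three steps, and puts all the stereochemistry into the small boron fragment. The forward sp3–sp2 coupling must proceed with retention at the cyclopropyl carbon and tolerate a free phenol next to the bromide and a methyl ester.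

9 from 8. The Cα=Cβ bond of the acrylate is cut back to an aldehyde. Ring A then comes from a commercial compound that already holds the bromide, the phenol and the para carbon in the right places. The forward olefination must be E-selective in the presence of the unprotected phenol.

7 from 5. The two bonds from the cyclopropane CH2 to its neighbours are cut (methylene transfer to an alkene), and the boronic acid is retraced to the boronic ester of a chiral diol. Because methylene transfer is stereospecific, the trans relationship reduces to E alkene geometry and the absolute configuration to a choice of alkene face that the diol can direct. The forward step demands high facial selectivity, survival of the C–B bond under the zinc carbenoid, and an auxiliary that leaves in the work-up.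

5 from 3 and 4. The two B–O bonds are cut. This separates the achiral alkenylboronic acid from the chiral diol, both simple. The forward condensation only has to be driven to completion by removal of water.

3 from 1. The C–B bond is cut, leading back to a terminal arylalkyne. The forward hydroboration must be anti-Markovnikov and syn so that only the E isomer forms.

## Other disconnections considered

Alternative 1: The cut runs through O1–C2 and C2–C3, so that C2 with ring C arrives as a one-carbon unit. In the forward step Cs2CO3 eliminates sulfinate from the sulfone A1 (4-bromo-2-{2-[(tert-butyldimethylsilyl)oxy]-1-(4-methylbenzenesulfonyl)ethyl}phenol) to release an ortho-quinone methide whose exocyclic carbon is the future C3. The same base converts the chiral sulfonium salt A2 ((2R,5R)-2,5-dimethyl-1-(3,4,5-trimethoxybenzyl)thiolan-1-ium triflate, or its enantiomer as the sense of induction requires) into a benzylic ylide. The ylide carbon adds to the methide carbon (C2–C3) and the phenoxide then displaces the thiolane at C2 (O1–C2), giving A3 (the silyl ether of the (2R,3S)-5-bromo-3-hydroxymethyl dihydrobenzofuran).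
- In its favour: it is convergent, forms ring B and both stereocenters in one operation under mild base, and should give the trans isomer because the betaine can equilibrate before displacement. It uses no toxic metal and leaves a C5 bromide for a later Heck reaction.
- Against it here: the methide derived from A1 has hydrogens next to the methide carbon and may tautomerise by a 1,5-hydrogen shift before the ylide arrives. The absolute configuration depends on face selection by a semi-stabilised benzyl ylide on a planar, short-lived methide. The chiral sulfide is stoichiometric, and a Heck reaction, an ester reduction and a desilylation must follow A3.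
- Comparison: at the ring-closing event the two plans are mechanistic equals, since both finish with O1 displacing a leaving group at C2 with inversion. The alternative is the better on convergence, on bonds formed in the key step (two against one) and on the absence of mercury. It is about equal in length (roughly eight to nine steps against eight). The chosen plan is the better on certainty of absolute configuration, because C3 is stored in the isolable cyclopropane 10 before ring B is made.

Alternative 2: The cut removes ring A itself: C3a–C7a and C4–C5 are broken and CO2 is added back. This leads to the 2-pyrone A4 (methyl 3-{[(1R,2S)-2-{[(tert-butyldimethylsilyl)oxy]methyl}-1-(3,4,5-trimethoxyphenyl)but-3-yn-1-yl]oxy}-2-oxo-2H-pyran-6-carboxylate). On heating, the tethered alkyne adds across C3 and C6 of the pyrone, the bridged lactone loses CO2, and A5 (methyl (2R,3S)-3-{[(tert-butyldimethylsilyl)oxy]methyl}-2-(3,4,5-trimethoxyphenyl)-2,3-dihydro-1-benzofuran-5-carboxylate) results.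
- In its favour: the key step creates no stereocenter and touches neither C2 nor C3. The tether fixes the regiochemistry, the loss of CO2 makes the sequence irreversible, and two rings and two C–C bonds form without any reagent.
- Against it here: the diene carries a donor at C3 and an acceptor at C6 while the dienophile is an unactivated terminal alkyne, so a high temperature is to be expected. At that temperature the trimethoxybenzylic C–O bond of A4, whose oxygen belongs to an acidic hydroxypyrone, may ionise or eliminate. The C2/C3 pair must be built beforehand in an acyclic precursor, and the hindered benzylic oxygen must be joined to the pyrone without loss of configuration. The C5 ester of A5 still lacks two carbons of the side chain.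
- Comparison: on skeletal gain per step and freedom from metals the alternative is the better. Its key step is the equal of the chosen one in that it cannot erode the trans relationship. It moves the stereochemical problem into an acyclic precursor instead of solving it, and it should be longer by several steps.

Alternative 3: The cut is C3–C3a, with the exocyclic carbon rejoined to ring A as a ketone, which gives the flavanone A6 ((2R)-6-bromo-2-(3,4,5-trimethoxyphenyl)-2,3-dihydro-4H-chromen-4-one). PhI(OAc)2 and H2SO4 in trimethyl orthoformate convert A6 into its enol ether, trivalent iodine adds at C3, and ring A carbon C4a shifts from C4 to C3 as the aryl iodide departs. C4 ends as the methyl ester of A7 (methyl (2R,3R)-5-bromo-2-(3,4,5-trimethoxyphenyl)-2,3-dihydro-1-benzofuran-3-carboxylate, 2,3-trans).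
- In its favour: it is the shortest of all the plans, uses cheap reagents and is trans-selective by mechanism. The ester is the direct precursor of the hydroxymethyl group and the bromide serves a later Heck reaction.
- Against it here: the only source of chirality is C2 of A6. Flavanones lose that configuration by reversible retro-oxa-Michael ring opening, which strong acid promotes, and A6 would itself need an asymmetric synthesis. The electron-rich ring C favours the competing 2,3-shift of ring C and is open to oxidation by trivalent iodine, while the bromine lowers the migratory aptitude of ring A.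
- Comparison: the alternative is the better on step count (roughly six to seven against eight) and on reagent hazard, and the equal on trans selectivity. In mechanism it is a cationic 1,2-shift on a substrate that can racemise, against a stereospecific displacement on a configurationally stable cyclopropane. For a single enantiomer the chosen plan is the better.

Key step: step 6

Assumption: the (S,S)-diamide 4 is taken to steer the methylene transfer of step 3 to the alkene face that gives the (1S,2S) acid 7; if the intrinsic sense of this auxiliary is the opposite, its (R,R) enantiomer is used and nothing else changes.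

## Route

Step 1
Reactants: 1 5-ethynyl-1,2,3-trimethoxybenzene
Product: 3 [(E)-2-(3,4,5-trimethoxyphenyl)ethenyl]boronic acid, via catechol alkenylboronate 2 (not isolated)
Conditions: catecholborane, THF, 70 °C; then H2O, rt
Reagents that add atoms: catecholborane (B1Oc2ccccc2O1); water (O)
Why: Hydroboration of a terminal arylalkyne with catecholborane is a syn, anti-Markovnikov addition, so boron ends on the terminal carbon and only the (E)-alkenylboronate 2 forms. Water cleaves the labile catechol ester, and the boronic acid 3 can be purified by crystallisation.

Step 2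
Reactants: 3 [(E)-2-(3,4,5-trimethoxyphenyl)ethenyl]boronic acid; 4 (2S,3S)-2,3-dihydroxy-N,N,N',N'-tetramethylbutanediamide
Product: 5 (4S,5S)-N,N,N',N'-tetramethyl-2-[(E)-2-(3,4,5-trimethoxyphenyl)ethenyl]-1,3,2-dioxaborolane-4,5-dicarboxamide
Conditions: MgSO4, CH2Cl2, rt
Reagents that add atoms: none
Why: Condensation of a boronic acid with a 1,2-diol to a five-membered boronic ester is an equilibrium that the drying agent drives to completion. It places a C2-symmetric chiral auxiliary on boron, directly next to the alkene; the moisture-sensitive ester 5 is used without chromatography.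

Step 3
Reactants: 5 (4S,5S)-N,N,N',N'-tetramethyl-2-[(E)-2-(3,4,5-trimethoxyphenyl)ethenyl]-1,3,2-dioxaborolane-4,5-dicarboxamide
Product: 7 [(1S,2S)-2-(3,4,5-trimethoxyphenyl)cyclopropyl]boronic acid, via tartramide cyclopropylboronate 6 (not isolated)
Conditions: Zn–Cu couple, CH2I2, Et2O, reflux; then H2O, rt
Reagents that add atoms: diiodomethane (ICI); water (O)
Why: Simmons–Smith cyclopropanation is a concerted, stereospecific methylene transfer, so the (E)-alkene can only give the trans cyclopropane. Both new stereocenters are set by the auxiliary, whose amide carbonyl groups bind the zinc carbenoid and deliver CH2 to one face of the alkenylboron unit. The tartramide ester 6 is labile to water, so the work-up frees acid 7, which as a boronic acid should crystallise and allow its stereochemical purity to be raised.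

Step 4
Reactants: 8 3-bromo-4-hydroxybenzaldehyde
Product: 9 methyl (2E)-3-(3-bromo-4-hydroxyphenyl)prop-2-enoate
Conditions: Ph3P=CHCO2Me, toluene, 90 °C
Reagents that add atoms: methyl (triphenylphosphoranylidene)acetate (COC(=O)C=P(c1ccccc1)(c1ccccc1)c1ccccc1)
Why: Wittig reaction with an ester-stabilised ylide, in which reversible adduct formation leads to the (E)-alkene. The ylide is mild enough to leave the phenol and the aryl bromide untouched.

Step 5
Reactants: 7 [(1S,2S)-2-(3,4,5-trimethoxyphenyl)cyclopropyl]boronic acid; 9 methyl (2E)-3-(3-bromo-4-hydroxyphenyl)prop-2-enoate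
Product: 10 methyl (2E)-3-{4-hydroxy-3-[(1S,2S)-2-(3,4,5-trimethoxyphenyl)cyclopropyl]phenyl}prop-2-enoate
Conditions: Pd(OAc)2 (5 mol %), SPhos (10 mol %), K3PO4, toluene/H2O, 90 °C
Reagents that add atoms: none
Why: Suzuki–Miyaura coupling: zerovalent palladium inserts into the C–Br bond, and both transmetalation of the cyclopropyl–boron bond and reductive elimination proceed with retention, so the (1S,2S) configuration of 7 is carried into 10. The cyclopropyl–palladium intermediate has no easy β-hydride elimination, and the bulky electron-rich phosphine allows oxidative addition even when the ortho phenol is deprotonated.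

Step 6
Reactants: 10 methyl (2E)-3-{4-hydroxy-3-[(1S,2S)-2-(3,4,5-trimethoxyphenyl)cyclopropyl]phenyl}prop-2-enoate
Product: 12 methyl (2E)-3-[(2R,3R)-3-[(chloromercurio)methyl]-2-(3,4,5-trimethoxyphenyl)-2,3-dihydro-1-benzofuran-5-yl]prop-2-enoate, via alkylmercury trifluoroacetate 11 (not isolated)
Conditions: Hg(OCOCF3)2 (1.1 equiv), CH2Cl2, 0 °C to rt; then aq NaCl
Reagents that add atoms: mercury bis(trifluoroacetate) (O=C(O[Hg]OC(=O)C(F)(F)F)C(F)(F)F); sodium chloride ([Na+].[Cl-])
Why: Divalent mercury attacks the unsubstituted CH2 corner of the cyclopropane in 10; the C2–CH2 bond stretches, positive charge builds on the trimethoxybenzylic carbon, and the ortho phenol oxygen closes on that carbon from the side opposite the departing CH2, which becomes the C–Hg carbon of 11. The closest known reaction type is the mercury-induced electrophilic ring opening of arylcyclopropanes, which puts the nucleophile on the benzylic carbon with inversion and which neighbouring oxygen groups are known to intercept intramolecularly; a phenol as the internal nucleophile on a 1,2-diarylcyclopropane is an untested combination of these known elements. Ring B (O1–C2–C3–C3a–C7a) closes in the 5-exo-tet mode, the breaking C2–CH2 bond lying outside the new ring. C2 is set by stereospecific inversion at the trimethoxybenzylic cyclopropane carbon, and C3 is the other cyclopropane carbon carried through untouched, so the (1S,2S)-trans cyclopropane maps onto the 2,3-trans ring with the absolute configuration of the target (the 3R descriptor of 11 and 12 arises only because CH2Hg outranks C2). The step needs cleavage of C2–CH2 and not of C3–CH2: the phenol can reach C2 through a five-membered transition state but C3 only through a four-membered one, and CH2Cl2 offers no external nucleophile better than trifluoroacetate. It also needs the cyclopropane to react before the arenes and the alkene: the acrylate is electron-poor, its para position lowers the reactivity of ring A, and arene mercuration is reversible in the trifluoroacetic acid that is released whereas the strain-releasing opening is not. Should C2 ionise in part, closure trans to the C3 substituent is still favoured and C3 alone fixes the enantiomeric series. Exchange with aqueous NaCl converts 11 into the stable chloride 12, which can be chromatographed.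

Step 7
Reactants: 12 methyl (2E)-3-[(2R,3R)-3-[(chloromercurio)methyl]-2-(3,4,5-trimethoxyphenyl)-2,3-dihydro-1-benzofuran-5-yl]prop-2-enoate
Product: 14 methyl (2E)-3-[(2R,3S)-3-(hydroxymethyl)-2-(3,4,5-trimethoxyphenyl)-2,3-dihydro-1-benzofuran-5-yl]prop-2-enoate, via primary hydroperoxide 13 (not isolated)
Conditions: NaBH4, O2 (bubbled), DMF, 0 °C
Reagents that add atoms: dioxygen (O=O)
Why: Oxidative demercuration: borohydride converts the alkylmercury chloride into an alkylmercury hydride that loses mercury to give the primary alkyl radical, which dissolved O2 captures faster than it abstracts hydrogen; the hydroperoxide 13 is reduced by borohydride in the same flask. The radical sits on the exocyclic CH2 carbon, so C2 and C3 keep their configuration, and an unsaturated ester is reduced only slowly by NaBH4 at 0 °C.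

Step 8
Reactants: 14 methyl (2E)-3-[(2R,3S)-3-(hydroxymethyl)-2-(3,4,5-trimethoxyphenyl)-2,3-dihydro-1-benzofuran-5-yl]prop-2-enoate
Product: 15 (2E)-3-[(2R,3S)-3-(hydroxymethyl)-2-(3,4,5-trimethoxyphenyl)-2,3-dihydro-1-benzofuran-5-yl]prop-2-en-1-ol
Conditions: iBu2AlH (4 equiv), CH2Cl2, −78 °C; then aq potassium sodium tartrate
Reagents that add atoms: none
Why: Reduction of an α,β-unsaturated ester with iBu2AlH at low temperature is a 1,2-reduction that gives the allylic alcohol with the (E)-alkene intact; one equivalent of hydride is consumed by the free hydroxyl group. No stereocenter is touched, and the neutral tartrate work-up spares the acid-sensitive benzylic ether and cinnamyl alcohol.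

## Compound list

1 | 5-ethynyl-1,2,3-trimethoxybenzene | COc1cc(C#C)cc(OC)c1OC | starting material
2 | 2-[(E)-2-(3,4,5-trimethoxyphenyl)ethenyl]-1,3,2-benzodioxaborole | COc1cc(/C=C/B2Oc3ccccc3O2)cc(OC)c1OC | intermediate (not isolated)
3 | [(E)-2-(3,4,5-trimethoxyphenyl)ethenyl]boronic acid | COc1cc(/C=C/B(O)O)cc(OC)c1OC | intermediate
4 | (2S,3S)-2,3-dihydroxy-N,N,N',N'-tetramethylbutanediamide (diamide of D-tartaric acid) | CN(C)C(=O)[C@@H](O)[C@H](O)C(=O)N(C)C | starting material
5 | (4S,5S)-N,N,N',N'-tetramethyl-2-[(E)-2-(3,4,5-trimethoxyphenyl)ethenyl]-1,3,2-dioxaborolane-4,5-dicarboxamide | COc1cc(/C=C/B2O[C@H](C(=O)N(C)C)[C@@H](C(=O)N(C)C)O2)cc(OC)c1OC | intermediate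
6 | (4S,5S)-N,N,N',N'-tetramethyl-2-[(1S,2S)-2-(3,4,5-trimethoxyphenyl)cyclopropyl]-1,3,2-dioxaborolane-4,5-dicarboxamide | COc1cc([C@H]2C[C@@H]2B3O[C@H](C(=O)N(C)C)[C@@H](C(=O)N(C)C)O3)cc(OC)c1OC | intermediate (not isolated)
7 | [(1S,2S)-2-(3,4,5-trimethoxyphenyl)cyclopropyl]boronic acid | COc1cc([C@H]2C[C@@H]2B(O)O)cc(OC)c1OC | intermediate
8 | 3-bromo-4-hydroxybenzaldehyde | O=Cc1ccc(O)c(Br)c1 | starting material
9 | methyl (2E)-3-(3-bromo-4-hydroxyphenyl)prop-2-enoate | COC(=O)/C=C/c1ccc(O)c(Br)c1 | intermediate
10 | methyl (2E)-3-{4-hydroxy-3-[(1S,2S)-2-(3,4,5-trimethoxyphenyl)cyclopropyl]phenyl}prop-2-enoate | COc1cc([C@H]2C[C@@H]2c3cc(/C=C/C(=O)OC)ccc3O)cc(OC)c1OC | intermediate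
11 | methyl (2E)-3-[(2R,3R)-3-{[(trifluoroacetoxy)mercurio]methyl}-2-(3,4,5-trimethoxyphenyl)-2,3-dihydro-1-benzofuran-5-yl]prop-2-enoate | COc1cc([C@@H]2Oc3ccc(/C=C/C(=O)OC)cc3[C@H]2C[Hg]OC(=O)C(F)(F)F)cc(OC)c1OC | intermediate (not isolated)
12 | methyl (2E)-3-[(2R,3R)-3-[(chloromercurio)methyl]-2-(3,4,5-trimethoxyphenyl)-2,3-dihydro-1-benzofuran-5-yl]prop-2-enoate (2,3-trans) | COc1cc([C@@H]2Oc3ccc(/C=C/C(=O)OC)cc3[C@H]2C[Hg]Cl)cc(OC)c1OC | intermediate
13 | methyl (2E)-3-[(2R,3S)-3-(hydroperoxymethyl)-2-(3,4,5-trimethoxyphenyl)-2,3-dihydro-1-benzofuran-5-yl]prop-2-enoate | COc1cc([C@@H]2Oc3ccc(/C=C/C(=O)OC)cc3[C@H]2COO)cc(OC)c1OC | intermediate (not isolated)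
14 | methyl (2E)-3-[(2R,3S)-3-(hydroxymethyl)-2-(3,4,5-trimethoxyphenyl)-2,3-dihydro-1-benzofuran-5-yl]prop-2-enoate | COc1cc([C@@H]2Oc3ccc(/C=C/C(=O)OC)cc3[C@H]2CO)cc(OC)c1OC | intermediate
15 | (2E)-3-[(2R,3S)-3-(hydroxymethyl)-2-(3,4,5-trimethoxyphenyl)-2,3-dihydro-1-benzofuran-5-yl]prop-2-en-1-ol | COc1cc([C@@H]2Oc3ccc(/C=C/CO)cc3[C@H]2CO)cc(OC)c1OC | target

## Step count and least certain steps

Total steps: 8. Longest linear sequence: 7 steps (1 → 3 → 5 → 7 → 10 → 12 → 14 → 15, steps 1, 2, 3, 5, 6, 7 and 8); step 4 is a one-step side branch.

Step 6 (key step). The most likely failure is opening of the ring in the other direction, with cleavage of C3–CH2 and the charge taken up by the ortho-hydroxyaryl ring. That ring is at least as good a donor toward C3 as ring C is toward C2, since the 4-methoxy group of ring C is twisted out of conjugation and the two meta methoxy groups withdraw. Also possible are diversion of the reagent into arene mercuration and capture of C2 by trifluoroacetate in place of the phenol. The fallback separates ring opening from ring closure; it sets out from 10 and comes back at 14.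
- Acetylation of 10 (Ac2O, pyridine) gives methyl (2E)-3-{4-(acetyloxy)-3-[(1S,2S)-2-(3,4,5-trimethoxyphenyl)cyclopropyl]phenyl}prop-2-enoate F1. Its acetoxyaryl ring is a poor donor, so only C2 can carry charge.
- Hydroxymercuration with external water (Hg(OCOCF3)2, THF/H2O, then aq NaCl) should give the anti adduct methyl (2E)-3-{4-(acetyloxy)-3-[(1R,2R)-3-(chloromercurio)-1-hydroxy-1-(3,4,5-trimethoxyphenyl)propan-2-yl]phenyl}prop-2-enoate F2.
- Oxidative demercuration as in step 7 gives methyl (2E)-3-{4-(acetyloxy)-3-[(1R,2S)-1,3-dihydroxy-1-(3,4,5-trimethoxyphenyl)propan-2-yl]phenyl}prop-2-enoate F3.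
- HCl in MeOH removes the aryl acetate to give methyl (2E)-3-{3-[(1R,2S)-1,3-dihydroxy-1-(3,4,5-trimethoxyphenyl)propan-2-yl]-4-hydroxyphenyl}prop-2-enoate F4. The same acid ionises the trimethoxybenzylic alcohol, and the phenol closes ring B under thermodynamic control, trans to the C3 substituent, which gives 14.

Step 3. The most likely failure is incomplete facial discrimination in the methylene transfer, because the auxiliary sits two bonds from the alkene and binds zinc only weakly, or induction in the unwanted sense. The fallback replaces auxiliary control by catalyst control; it sets out from 1 and comes back at 10.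
- Deprotonation of 1 with nBuLi and addition to paraformaldehyde gives 3-(3,4,5-trimethoxyphenyl)prop-2-yn-1-ol F5.
- Semihydrogenation (H2, Pd/CaCO3 poisoned with Pb(OAc)2, quinoline, EtOAc) gives (2Z)-3-(3,4,5-trimethoxyphenyl)prop-2-en-1-ol F6.
- (EtO)2P(O)Cl and pyridine give diethyl (2Z)-3-(3,4,5-trimethoxyphenyl)prop-2-en-1-yl phosphate F7.
- Enantioselective copper-catalysed borylative cyclisation (CuCl, a chiral bisphosphine such as QuinoxP* in the enantiomer that leads to the 1S,2S product, KOtBu, B2pin2, THF) adds a boryl–copper species across the alkene. The benzylic C–Cu bond then displaces the phosphate, which gives 4,4,5,5-tetramethyl-2-[(1S,2S)-2-(3,4,5-trimethoxyphenyl)cyclopropyl]-1,3,2-dioxaborolane F8.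
- F8 is coupled with 9 under the conditions of step 5, with retention, to give 10.

Step 5. The most likely failure is slow oxidative addition once the ortho phenol is deprotonated. A long reaction time would then allow protodeboronation of the secondary cyclopropylboronic acid and partial saponification of the methyl ester by hot aqueous phosphate. The fallback masks the acidic hydroxyl group; it sets out from 9 and comes back at 10.
- Silylation of 9 (TBSCl, imidazole, DMF) gives methyl (2E)-3-{3-bromo-4-[(tert-butyldimethylsilyl)oxy]phenyl}prop-2-enoate F9.
- Coupling with 7 (Pd(OAc)2, SPhos, K3PO4, toluene with a trace of water) gives methyl (2E)-3-{4-[(tert-butyldimethylsilyl)oxy]-3-[(1S,2S)-2-(3,4,5-trimethoxyphenyl)cyclopropyl]phenyl}prop-2-enoate F10.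
- Bu4NF in THF at 0 °C removes the silyl group and gives 10.

Step 7. The most likely failure is hydrogen capture by the alkyl radical in place of oxygen capture (reductive demercuration), which grows when oxygen transfer into the solution is slow, together with some conjugate reduction of the acrylate by borohydride. The fallback is a polar exchange of C–Hg for C–O; it sets out from 12 and comes back at 15.
- Iododemercuration of 12 (I2, CH2Cl2, rt) gives methyl (2E)-3-[(2R,3R)-3-(iodomethyl)-2-(3,4,5-trimethoxyphenyl)-2,3-dihydro-1-benzofuran-5-yl]prop-2-enoate F11.
- Displacement with CsOAc in DMF at 50 °C gives methyl (2E)-3-[(2R,3S)-3-[(acetyloxy)methyl]-2-(3,4,5-trimethoxyphenyl)-2,3-dihydro-1-benzofuran-5-yl]prop-2-enoate F12.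
- iBu2AlH under the conditions of step 8 reduces both esters at once and gives 15 directly.

## Further compounds

F1 | step 6 | methyl (2E)-3-{4-(acetyloxy)-3-[(1S,2S)-2-(3,4,5-trimethoxyphenyl)cyclopropyl]phenyl}prop-2-enoate | COc1cc([C@H]2C[C@@H]2c3cc(/C=C/C(=O)OC)ccc3OC(C)=O)cc(OC)c1OC
F2 | step 6 | methyl (2E)-3-{4-(acetyloxy)-3-[(1R,2R)-3-(chloromercurio)-1-hydroxy-1-(3,4,5-trimethoxyphenyl)propan-2-yl]phenyl}prop-2-enoate | COc1cc([C@H](O)[C@H](C[Hg]Cl)c2cc(/C=C/C(=O)OC)ccc2OC(C)=O)cc(OC)c1OC
F3 | step 6 | methyl (2E)-3-{4-(acetyloxy)-3-[(1R,2S)-1,3-dihydroxy-1-(3,4,5-trimethoxyphenyl)propan-2-yl]phenyl}prop-2-enoate | COc1cc([C@H](O)[C@H](CO)c2cc(/C=C/C(=O)OC)ccc2OC(C)=O)cc(OC)c1OC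
F4 | step 6 | methyl (2E)-3-{3-[(1R,2S)-1,3-dihydroxy-1-(3,4,5-trimethoxyphenyl)propan-2-yl]-4-hydroxyphenyl}prop-2-enoate | COc1cc([C@H](O)[C@H](CO)c2cc(/C=C/C(=O)OC)ccc2O)cc(OC)c1OC
F5 | step 3 | 3-(3,4,5-trimethoxyphenyl)prop-2-yn-1-ol | COc1cc(C#CCO)cc(OC)c1OC
F6 | step 3 | (2Z)-3-(3,4,5-trimethoxyphenyl)prop-2-en-1-ol | COc1cc(/C=C\CO)cc(OC)c1OC
F7 | step 3 | diethyl (2Z)-3-(3,4,5-trimethoxyphenyl)prop-2-en-1-yl phosphate | CCOP(=O)(OCC)OC/C=C\c1cc(OC)c(OC)c(OC)c1
F8 | step 3 | 4,4,5,5-tetramethyl-2-[(1S,2S)-2-(3,4,5-trimethoxyphenyl)cyclopropyl]-1,3,2-dioxaborolane | COc1cc([C@H]2C[C@@H]2B3OC(C)(C)C(C)(C)O3)cc(OC)c1OC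
F9 | step 5 | methyl (2E)-3-{3-bromo-4-[(tert-butyldimethylsilyl)oxy]phenyl}prop-2-enoate | COC(=O)/C=C/c1ccc(O[Si](C)(C)C(C)(C)C)c(Br)c1
F10 | step 5 | methyl (2E)-3-{4-[(tert-butyldimethylsilyl)oxy]-3-[(1S,2S)-2-(3,4,5-trimethoxyphenyl)cyclopropyl]phenyl}prop-2-enoate | COc1cc([C@H]2C[C@@H]2c3cc(/C=C/C(=O)OC)ccc3O[Si](C)(C)C(C)(C)C)cc(OC)c1OC
F11 | step 7 | methyl (2E)-3-[(2R,3R)-3-(iodomethyl)-2-(3,4,5-trimethoxyphenyl)-2,3-dihydro-1-benzofuran-5-yl]prop-2-enoate | COc1cc([C@@H]2Oc3ccc(/C=C/C(=O)OC)cc3[C@H]2CI)cc(OC)c1OC
F12 | step 7 | methyl (2E)-3-[(2R,3S)-3-[(acetyloxy)methyl]-2-(3,4,5-trimethoxyphenyl)-2,3-dihydro-1-benzofuran-5-yl]prop-2-enoate | COc1cc([C@@H]2Oc3ccc(/C=C/C(=O)OC)cc3[C@H]2COC(C)=O)cc(OC)c1OC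
A1 | alternative 1 | 4-bromo-2-{2-[(tert-butyldimethylsilyl)oxy]-1-(4-methylbenzenesulfonyl)ethyl}phenol (racemic at the sulfonyl-bearing carbon) | Cc1ccc(cc1)S(=O)(=O)C(CO[Si](C)(C)C(C)(C)C)c1cc(Br)ccc1O
A2 | alternative 1 | (2R,5R)-2,5-dimethyl-1-(3,4,5-trimethoxybenzyl)thiolan-1-ium trifluoromethanesulfonate | C[C@@H]1CC[C@@H](C)[S+]1Cc2cc(OC)c(OC)c(OC)c2.[O-]S(=O)(=O)C(F)(F)F
A3 | alternative 1 | tert-butyl{[(2R,3S)-5-bromo-2-(3,4,5-trimethoxyphenyl)-2,3-dihydro-1-benzofuran-3-yl]methoxy}dimethylsilane | COc1cc([C@@H]2Oc3ccc(Br)cc3[C@H]2CO[Si](C)(C)C(C)(C)C)cc(OC)c1OC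
A4 | alternative 2 | methyl 3-{[(1R,2S)-2-{[(tert-butyldimethylsilyl)oxy]methyl}-1-(3,4,5-trimethoxyphenyl)but-3-yn-1-yl]oxy}-2-oxo-2H-pyran-6-carboxylate | COc1cc([C@H](Oc2ccc(C(=O)OC)oc2=O)[C@@H](C#C)CO[Si](C)(C)C(C)(C)C)cc(OC)c1OC
A5 | alternative 2 | methyl (2R,3S)-3-{[(tert-butyldimethylsilyl)oxy]methyl}-2-(3,4,5-trimethoxyphenyl)-2,3-dihydro-1-benzofuran-5-carboxylate | COc1cc([C@@H]2Oc3ccc(C(=O)OC)cc3[C@H]2CO[Si](C)(C)C(C)(C)C)cc(OC)c1OC
A6 | alternative 3 | (2R)-6-bromo-2-(3,4,5-trimethoxyphenyl)-2,3-dihydro-4H-chromen-4-one | COc1cc([C@H]2CC(=O)c3cc(Br)ccc3O2)cc(OC)c1OC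
A7 | alternative 3 | methyl (2R,3R)-5-bromo-2-(3,4,5-trimethoxyphenyl)-2,3-dihydro-1-benzofuran-3-carboxylate (2,3-trans) | COc1cc([C@@H]2Oc3ccc(Br)cc3[C@H]2C(=O)OC)cc(OC)c1OC
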